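**Target as read from the SMILES:** (5Z)-5-[(2S,6Z,10E)-13-(furan-3-yl)-2,6,10-trimethyltrideca-6,10-dien-1-ylidene]-4-hydroxy-3-methylfuran-2(5H)-one. It has one stereocentre (S), a Z-alkylidene tetronic acid, a 6Z and a 10E trisubstituted olefin, and a 3-furyl end.

**Retrosynthetic overview**
1. Target ⇒ its 4-O-methyl ether (last step is O-demethylation). No ring is formed in the route: the furan and the butenolide are both bought, so there is no ring-forming order.
2. 6Z olefin ⇒ B-alkyl Suzuki coupling of a (Z)-2-iodoalkene (right half) with the 9-BBN adduct of a terminal alkene (left half).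
3. Left half ⇒ aldol condensation of methyl 3-methyltetronate with (S)-2-methylpent-4-enal ⇒ enantioselective mono-hydroformylation of symmetric penta-1,4-diene (key step, sets the only stereocentre).
4. Right half ⇒ iodo-Wittig olefination of an E-aldehyde ⇒ hydroboration/Suzuki coupling of an E-dienol with 3-bromofuran ⇒ carboalumination/vinylation of pent-4-yn-1-ol (sets the 10E olefin).

Assumption: methyl 3-methyltetronate (4-methoxy-3-methylfuran-2(5H)-one) is bought as a catalogue compound.

**Step 1**
Reactants: 1 penta-1,4-diene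
Product: 2 (2S)-2-methylpent-4-enal
Conditions: 1 (3 equiv), Rh(acac)(CO)2 (0.4 mol%), S-selective enantiomer of BOBPHOS (0.5 mol%), CO/H2 1:1 (5 bar), toluene, 20 °C, to about one third conversion of 1; fractional distillation
Reagents that add atoms: carbon monoxide, [C-]#[O+]
Why: Proposed new method: Rh–H/BOBPHOS catalysts turn unactivated 1-alkenes such as hex-1-ene and allylbenzene into the branched 2-methyl aldehydes in about 90% ee (branched-selective asymmetric hydroformylation is the closest known reaction), and the same Rh–H insertion at C2, CO insertion and hydrogenolysis on one of the two equivalent vinyl groups of the diene breaks its symmetry and creates the only stereocentre (S, by catalyst-controlled face selection); excess diene and partial conversion hold back double hydroformylation, the low temperature holds back isomerisation to penta-1,3-diene, and the linear hex-5-enal (about 20% expected) should boil about 10 °C higher and be removed in the distillation.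

**Step 2**
Reactants: 2 (2S)-2-methylpent-4-enal; 3 4-methoxy-3-methylfuran-2(5H)-one
Product: 7 (5Z)-4-methoxy-3-methyl-5-[(2S)-2-methylpent-4-en-1-ylidene]furan-2(5H)-one, via lithiated tetronate 4 (not isolated), via lithium aldolate 5 (not isolated), via mesylate 6 (not isolated)
Conditions: LiN(i-Pr)2, THF, −78 °C; then 2; then MsCl, −78 to 0 °C; then DBU, rt
Reagents that add atoms: none
Why: Pattenden-type aldol condensation in which the C5-lithiated tetronate adds to the aldehyde at −78 °C faster than it enolises it (the α-stereocentre of 2 is kept), and mesylation/E1cB elimination gives the favoured Z-alkylidene (alkyl group syn to the ring oxygen, away from the 4-OMe) while erasing the two transient centres.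

**Step 3**
Reactants: 8 pent-4-yn-1-ol; 9 bromoethene
Product: 11 (4E)-4-methylhepta-4,6-dien-1-ol, via alkenylalane 10 (not isolated)
Conditions: Me3Al (3 equiv), Cp2ZrCl2 (0.25 equiv), CH2Cl2, 0 °C to rt; then 9 (1 M in THF), Pd(PPh3)4 (5 mol%), ZnCl2 (0.2 equiv), rt
Reagents that add atoms: trimethylaluminium, C[Al](C)C
Why: Negishi Zr-catalysed carboalumination adds Me and Al syn across the terminal alkyne (Me to the inner carbon, hydroxyl carried as its aluminium alkoxide) to give the E-alkenylalane, and the Pd-catalysed Negishi-type coupling with vinyl bromide proceeds with retention to the E-diene.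

**Step 4**
Reactants: 11 (4E)-4-methylhepta-4,6-dien-1-ol; 12 3-bromofuran
Product: 14 (4E)-7-(furan-3-yl)-4-methylhept-4-en-1-ol, via alkylborane 13 (not isolated)
Conditions: 9-BBN (2.2 equiv), THF, 0 °C to rt; then 12, Pd(dppf)Cl2 (5 mol%), 3 M aq NaOH, THF, 65 °C
Reagents that add atoms: none
Why: 9-BBN hydroborates only the monosubstituted terminus of the diene (anti-Markovnikov, the trisubstituted alkene is inert), and the homoallylic B-alkyl-9-BBN undergoes Suzuki–Miyaura B-alkyl coupling with 3-bromofuran without touching the E-olefin.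

**Step 5**
Reactants: 14 (4E)-7-(furan-3-yl)-4-methylhept-4-en-1-ol
Product: 15 (4E)-7-(furan-3-yl)-4-methylhept-4-enal
Conditions: n-Pr4N[RuO4] (5 mol%), NMO, 4 Å molecular sieves, CH2Cl2, rt
Reagents that add atoms: none
Why: Ley–Griffith oxidation stops at the aldehyde and leaves the furan and the trisubstituted alkene alone.

**Step 6**
Reactants: 15 (4E)-7-(furan-3-yl)-4-methylhept-4-enal; 16 ethyltriphenylphosphonium iodide
Product: 20 3-[(3E,7Z)-8-iodo-4-methylnona-3,7-dien-1-yl]furan, via ethylidene ylide 17 (not isolated), via iodophosphonium salt 18 (not isolated), via iodo ylide 19 (not isolated)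
Conditions: 16, n-BuLi, THF, rt; then I2, −78 °C; then NaN(SiMe3)2, −20 °C; then 15, −78 to −20 °C
Reagents that add atoms: iodine, [I][I]
Why: Stork–Zhao-type Wittig olefination in which the non-stabilised α-iodo ylide reacts under kinetic control to give the (Z)-2-iodoalkene (iodine cis to the chain, typically about 10:1), which fixes the geometry of the future 6Z olefin.

**Step 7**
Reactants: 7 (5Z)-4-methoxy-3-methyl-5-[(2S)-2-methylpent-4-en-1-ylidene]furan-2(5H)-one; 20 3-[(3E,7Z)-8-iodo-4-methylnona-3,7-dien-1-yl]furan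
Product: 22 (5Z)-5-[(2S,6Z,10E)-13-(furan-3-yl)-2,6,10-trimethyltrideca-6,10-dien-1-ylidene]-4-methoxy-3-methylfuran-2(5H)-one, via alkylborane 21 (not isolated)
Conditions: 7 (1.3 equiv), 9-BBN (1.4 equiv), THF, 0 °C to rt; then 20, Pd(dppf)Cl2 (10 mol%), AsPh3 (10 mol%), Cs2CO3, DMF/THF/H2O, rt
Reagents that add atoms: none
Why: Chemoselective hydroboration of the monosubstituted alkene (the conjugated ylidene and the lactone are inert to 9-BBN at rt) followed by Suzuki–Miyaura B-alkyl coupling with retention at the iodoalkene gives the Z-trisubstituted olefin, and the mild carbonate base leaves the methyl tetronate and the stereocentre untouched.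

**Step 8**
Reactants: 22 (5Z)-5-[(2S,6Z,10E)-13-(furan-3-yl)-2,6,10-trimethyltrideca-6,10-dien-1-ylidene]-4-methoxy-3-methylfuran-2(5H)-one
Product: 24 (5Z)-5-[(2S,6Z,10E)-13-(furan-3-yl)-2,6,10-trimethyltrideca-6,10-dien-1-ylidene]-4-hydroxy-3-methylfuran-2(5H)-one (CNP0168546.4), via sodium tetronate 23 (not isolated)
Conditions: NaSEt (3 equiv), DMF, rt; then cold 1 M HCl
Reagents that add atoms: none
Why: SN2 O-demethylation of the vinylogous carbonate by thiolate (the tetronate anion is a good leaving group) and acidification free the tetronic acid without touching olefin geometry or the stereocentre.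

**Compound list**
1 | penta-1,4-diene | C=CCC=C | starting material
2 | (2S)-2-methylpent-4-enal | O=C[C@@H](C)CC=C | intermediate
3 | 4-methoxy-3-methylfuran-2(5H)-one (methyl 3-methyltetronate) | COC1=C(C)C(=O)OC1 | starting material
4 | (3-methoxy-4-methyl-5-oxo-2,5-dihydrofuran-2-yl)lithium (3 lithiated at C5) | [Li]C1OC(=O)C(C)=C1OC | intermediate
5 | lithium (2S)-1-(3-methoxy-4-methyl-5-oxo-2,5-dihydrofuran-2-yl)-2-methylpent-4-en-1-olate (mixture at the two new centres) | [Li]OC(C1OC(=O)C(C)=C1OC)[C@@H](C)CC=C | intermediate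
6 | (2S)-1-(3-methoxy-4-methyl-5-oxo-2,5-dihydrofuran-2-yl)-2-methylpent-4-en-1-yl methanesulfonate (mixture at the two new centres) | CS(=O)(=O)OC(C1OC(=O)C(C)=C1OC)[C@@H](C)CC=C | intermediate
7 | (5Z)-4-methoxy-3-methyl-5-[(2S)-2-methylpent-4-en-1-ylidene]furan-2(5H)-one | CC1=C(OC)/C(=C/[C@@H](C)CC=C)OC1=O | intermediate
8 | pent-4-yn-1-ol | C#CCCCO | starting material
9 | bromoethene (vinyl bromide) | C=CBr | starting material
10 | dimethyl{[(4E)-5-(dimethylalumanyl)-4-methylpent-4-en-1-yl]oxy}alumane | C[Al](C)OCCC/C(C)=C/[Al](C)C | intermediate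
11 | (4E)-4-methylhepta-4,6-dien-1-ol | OCCC/C(C)=C/C=C | intermediate
12 | 3-bromofuran | Brc1ccoc1 | starting material
13 | 9-{(3E)-7-[(9-borabicyclo[3.3.1]nonan-9-yl)oxy]-4-methylhept-3-en-1-yl}-9-borabicyclo[3.3.1]nonane | O(B1C2CCCC1CCC2)CCC/C(C)=C/CCB1C2CCCC1CCC2 | intermediate
14 | (4E)-7-(furan-3-yl)-4-methylhept-4-en-1-ol | OCCC/C(C)=C/CCc1ccoc1 | intermediate
15 | (4E)-7-(furan-3-yl)-4-methylhept-4-enal | O=CCC/C(C)=C/CCc1ccoc1 | intermediate
16 | ethyltriphenylphosphonium iodide | CC[P+](c1ccccc1)(c1ccccc1)c1ccccc1.[I-] | starting material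
17 | ethylidenetriphenylphosphorane | CC=P(c1ccccc1)(c1ccccc1)c1ccccc1 | intermediate
18 | (1-iodoethyl)triphenylphosphonium iodide | CC(I)[P+](c1ccccc1)(c1ccccc1)c1ccccc1.[I-] | intermediate
19 | (1-iodoethylidene)triphenylphosphorane | CC(I)=P(c1ccccc1)(c1ccccc1)c1ccccc1 | intermediate
20 | 3-[(3E,7Z)-8-iodo-4-methylnona-3,7-dien-1-yl]furan | C/C(I)=C/CC/C(C)=C/CCc1ccoc1 | intermediate
21 | (5Z)-5-[(2S)-5-(9-borabicyclo[3.3.1]nonan-9-yl)-2-methylpentylidene]-4-methoxy-3-methylfuran-2(5H)-one | CC1=C(OC)/C(=C/[C@@H](C)CCCB2C3CCCC2CCC3)OC1=O | intermediate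
22 | (5Z)-5-[(2S,6Z,10E)-13-(furan-3-yl)-2,6,10-trimethyltrideca-6,10-dien-1-ylidene]-4-methoxy-3-methylfuran-2(5H)-one | CC1=C(OC)/C(=C/[C@@H](C)CCC/C(C)=C\CC/C(C)=C/CCc2ccoc2)OC1=O | intermediate
23 | sodium (5Z)-5-[(2S,6Z,10E)-13-(furan-3-yl)-2,6,10-trimethyltrideca-6,10-dien-1-ylidene]-3-methyl-2-oxo-2,5-dihydrofuran-4-olate | CC1=C([O-])/C(=C/[C@@H](C)CCC/C(C)=C\CC/C(C)=C/CCc2ccoc2)OC1=O.[Na+] | intermediate
24 | (5Z)-5-[(2S,6Z,10E)-13-(furan-3-yl)-2,6,10-trimethyltrideca-6,10-dien-1-ylidene]-4-hydroxy-3-methylfuran-2(5H)-one (CNP0168546.4) | CC1=C(O)/C(=C/[C@@H](C)CCC/C(C)=C\CC/C(C)=C/CCc2ccoc2)OC1=O | target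

**Step count:** 8 steps in total. Longest linear sequence: 6 steps (8 → 11 → 14 → 15 → 20 → 22 → 24).

**Steps most likely to fail, with fallbacks**

Step 1 is the riskiest. This diene has not been used in branched-selective asymmetric hydroformylation, and the step is the only source of enantiopurity (about 90% ee expected, carried unchanged to 24). The fallback sets out from 1 and comes back at 2. It replaces hydroformylation by Zr-catalysed asymmetric carboalumination of the same diene: 1 (excess), Me3Al and (+)-bis(1-neomenthylindenyl)zirconium dichloride, (+)-(NMI)2ZrCl2 (3 mol%), in CH2Cl2 give dimethyl[(2S)-2-methylpent-4-en-1-yl]alumane F1, which O2 oxidises to (2S)-2-methylpent-4-en-1-ol F2 (about 75–80% ee expected). Amano PS lipase with vinyl acetate, expected to acetylate the S alcohol faster, is run to about 80% conversion to give (2S)-2-methylpent-4-en-1-yl acetate F3 (aiming at ≥97% ee). K2CO3 in MeOH returns F2, and n-Pr4N[RuO4]/NMO oxidises it to 2. This costs three extra steps but gives higher ee and no linear isomer.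

Step 4 is the second risk, in the regiochemistry of the diene hydroboration and in the coupling to the electron-rich 3-bromofuran. The fallback sets out from 8 and comes back at 14, bypassing diene 11 by moving the boron to the furan partner. The carboalumination of 8 (through alkenylalane 10) is quenched with I2 to give (4E)-5-iodo-4-methylpent-4-en-1-ol F4. Furan-3-carbaldehyde and Ph3P=CH2 give 3-ethenylfuran F5, which 9-BBN converts to 9-[2-(furan-3-yl)ethyl]-9-borabicyclo[3.3.1]nonane F6. Coupling of F6 with F4 (Pd(dppf)Cl2, aq NaOH, THF) gives 14.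

Step 6 is the third risk: α-iodo-ylide olefinations give modest yields and the Z:E ratio can erode. The fallback sets out from 15 and comes back at 22. CBr4/PPh3 converts 15 into 3-[(3E)-8,8-dibromo-4-methylocta-3,7-dien-1-yl]furan F7. Pd-catalysed trans-selective monomethylation (Me2Zn, Pd(DPEphos)Cl2, THF) replaces only the bromine trans to the chain and gives 3-[(3E,7Z)-8-bromo-4-methylnona-3,7-dien-1-yl]furan F8. F8 then takes the place of 20 in the coupling with 21 under the step 7 conditions to give 22.

**Further compounds**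
F1 | step 1 | dimethyl[(2S)-2-methylpent-4-en-1-yl]alumane | C[Al](C)C[C@@H](C)CC=C
F2 | step 1 | (2S)-2-methylpent-4-en-1-ol | OC[C@@H](C)CC=C
F3 | step 1 | (2S)-2-methylpent-4-en-1-yl acetate | CC(=O)OC[C@@H](C)CC=C
F4 | step 4 | (4E)-5-iodo-4-methylpent-4-en-1-ol | OCCC/C(C)=C/I
F5 | step 4 | 3-ethenylfuran | C=Cc1ccoc1
F6 | step 4 | 9-[2-(furan-3-yl)ethyl]-9-borabicyclo[3.3.1]nonane | C(Cc1ccoc1)B1C2CCCC1CCC2
F7 | step 6 | 3-[(3E)-8,8-dibromo-4-methylocta-3,7-dien-1-yl]furan | BrC(Br)=CCC/C(C)=C/CCc1ccoc1
F8 | step 6 | 3-[(3E,7Z)-8-bromo-4-methylnona-3,7-dien-1-yl]furan | C/C(Br)=C/CC/C(C)=C/CCc1ccoc1
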